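**Retrosynthetic overview** (target locants: ring C1 = C–CH3, C2 = epoxide CH, C3 = CH–OAng, C4 = branch carbon, C5 = CH–OAng, C6 = CH–OH; C7 = C(=C14H2); C8 = side-chain CH–OAng; C10/C11 = side-chain epoxide)
1. Target ⇐ Shi epoxidation of C10=C11 ⇐ hydroxyl-directed epoxidation of C1=C2 ⇐ Luche reduction at C6 ⇐ angeloylations carried out around a C6 ketone, which tells the C6 oxygen apart from those at C3, C5 and C8.
2. Cyclohexene ring ⇐ one-flask chromium/nickel [3+3] annulation: C3–C4 by allylation of (Z)-3-iodobut-2-enal (supplies C1, C2, C3 and the ring methyl) and C1–C6 by alkenyl addition to the masked C6 aldehyde of the C4–C14 piece.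
3. Enabling feature: C3 is a homoallylic carbinol next to C4, which carries the exocyclic C7=C14 methylene; C6 is an allylic carbinol on the C1(CH3)=C2 alkene; and the C8 oxygen lies five atoms from C6, so C6–C5–C4–C7–C8–O can be held as a 3,6-dihydro-2H-pyran lactol that masks the aldehyde, locks the allyl geometry and shields one face.
4. Lactol bromide ⇐ alkynyl ketone (asymmetric transfer hydrogenation sets C5) ⇒ directed trans-hydroalumination/iodination ⇒ Nozaki–Hiyama–Kishi coupling with 4-methylpent-3-enal, oxidation, CBS reduction (sets C8).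
5. Ring order: temporary dihydropyran (step 9) → cyclohexene with opening of the pyran (step 13) → C1–C2 epoxide (step 19) → side-chain epoxide (step 20).

Key step: step 13

Remark: running text uses the target locants above; "configured as in the target" means the same arrangement in space, whatever the CIP letter of the intermediate.
Assumption: organometallic species formed in the flask (lithium acetylide, alkenylalanate, organochromium reagents) are treated as reactive forms of the numbered compounds and are not numbered separately.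

**Step 1**
Reactants: 1 tert-butyldimethyl(prop-2-yn-1-yloxy)silane; 2 ethyl 2,2-diethoxyacetate
Product: 3 5-[(tert-butyldimethylsilyl)oxy]-1,1-diethoxypent-3-yn-2-one
Conditions: n-BuLi, THF, −78 °C; then 2, −78 → −40 °C; aq. NH4Cl
Reagents that add atoms: none
Why: Nucleophilic acyl substitution of the ester by the lithium acetylide should stop at the ynone, because the α,α-dialkoxy tetrahedral adduct is held as a lithium chelate until the quench (acetylide acylation; no stereocentre).

**Step 2**
Reactants: 3 5-[(tert-butyldimethylsilyl)oxy]-1,1-diethoxypent-3-yn-2-one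
Product: 4 (2R)-5-[(tert-butyldimethylsilyl)oxy]-1,1-diethoxypent-3-yn-2-ol
Conditions: Ru[(S,S)-TsNCH(C6H5)CH(C6H5)NH](p-cymene) (1 mol %), i-PrOH, rt
Reagents that add atoms: none
Why: Noyori asymmetric transfer hydrogenation of an alkynyl ketone; with the (S,S) catalyst hydride should go to the face that puts the alkynyl group where aryl sits in aryl ketones, which is the 2R alcohol here because CH(OEt)2 outranks the alkynyl group (this carbon becomes C5).

**Step 3**
Reactants: 4 (2R)-5-[(tert-butyldimethylsilyl)oxy]-1,1-diethoxypent-3-yn-2-ol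
Product: 5 (2R,3Z)-5-[(tert-butyldimethylsilyl)oxy]-1,1-diethoxy-4-iodopent-3-en-2-ol
Conditions: NaAlH2(OCH2CH2OCH3)2, THF, −20 → 0 °C; EtOAc; then I2, THF, −78 → 0 °C
Reagents that add atoms: iodine, II
Why: Hydroxyl-directed trans-hydroalumination of the propargylic alcohol puts hydride on the near alkyne carbon and aluminium on the far one inside a five-membered alkoxyalanate, so iodinolysis with retention should give the Z-iodide with iodine cis to the carbinol carbon; the silyl ether is too poor a leaving group for allene formation at this temperature.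

**Step 4**
Reactants: 5 (2R,3Z)-5-[(tert-butyldimethylsilyl)oxy]-1,1-diethoxy-4-iodopent-3-en-2-ol
Product: 6 (2R,3Z)-5-[(tert-butyldimethylsilyl)oxy]-1,1-diethoxy-4-iodo-2-[(triisopropylsilyl)oxy]pent-3-ene
Conditions: i-Pr3SiOTf, 2,6-lutidine, CH2Cl2, −78 → 0 °C
Reagents that add atoms: triisopropylsilyl triflate, CC(C)[Si](OS(=O)(=O)C(F)(F)F)(C(C)C)C(C)C
Why: Silyl ether formation from a secondary alcohol with a silyl triflate and a hindered base; the bulky, non-leaving triisopropylsilyl ether later shields one ring face and the neighbouring hydroxyl.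

**Step 5**
Reactants: 7 4-methylpent-3-en-1-ol
Product: 8 4-methylpent-3-enal
Conditions: Dess–Martin periodinane, NaHCO3, CH2Cl2, 0 °C; used at once as a solution
Reagents that add atoms: none
Why: Dess–Martin oxidation of a primary alcohol stops at the aldehyde under buffered conditions that should not move the β,γ double bond into conjugation.

**Step 6**
Reactants: 6 (2R,3Z)-5-[(tert-butyldimethylsilyl)oxy]-1,1-diethoxy-4-iodo-2-[(triisopropylsilyl)oxy]pent-3-ene; 8 4-methylpent-3-enal
Product: 9 (2R,3Z)-4-{[(tert-butyldimethylsilyl)oxy]methyl}-1,1-diethoxy-8-methyl-2-[(triisopropylsilyl)oxy]nona-3,7-dien-5-ol (both C5 epimers)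
Conditions: CrCl2 (4 equiv), NiCl2 (1 mol %), DMSO, rt
Reagents that add atoms: none
Why: Nozaki–Hiyama–Kishi coupling: nickel-catalysed formation of the alkenylchromium with retention of alkene geometry and chemoselective 1,2-addition to the aldehyde beside acetal and silyl ethers; the new carbinol centre is not controlled and is erased in step 7.

**Step 7**
Reactants: 9 (2R,3Z)-4-{[(tert-butyldimethylsilyl)oxy]methyl}-1,1-diethoxy-8-methyl-2-[(triisopropylsilyl)oxy]nona-3,7-dien-5-ol
Product: 10 (2R,3Z)-4-{[(tert-butyldimethylsilyl)oxy]methyl}-1,1-diethoxy-8-methyl-2-[(triisopropylsilyl)oxy]nona-3,7-dien-5-one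
Conditions: Dess–Martin periodinane, NaHCO3, CH2Cl2, 0 °C
Reagents that add atoms: none
Why: Dess–Martin oxidation of the allylic alcohol converges both epimers to one enone under buffered conditions that spare the acetal and the silyl ethers.

**Step 8**
Reactants: 10 (2R,3Z)-4-{[(tert-butyldimethylsilyl)oxy]methyl}-1,1-diethoxy-8-methyl-2-[(triisopropylsilyl)oxy]nona-3,7-dien-5-one
Product: 11 (2R,3Z,5S)-4-{[(tert-butyldimethylsilyl)oxy]methyl}-1,1-diethoxy-8-methyl-2-[(triisopropylsilyl)oxy]nona-3,7-dien-5-ol
Conditions: (R)-2-methyl-CBS-oxazaborolidine (0.3 equiv), catecholborane, toluene, −78 °C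
Reagents that add atoms: none
Why: Corey–Bakshi–Shibata reduction of an α-substituted enone, with the alkenyl group as the large and CH2 as the small substituent, should give the 5S allylic alcohol (the later C8) under catalyst control; catecholborane at −78 °C should not hydroborate the trisubstituted alkene.

**Step 9**
Reactants: 11 (2R,3Z,5S)-4-{[(tert-butyldimethylsilyl)oxy]methyl}-1,1-diethoxy-8-methyl-2-[(triisopropylsilyl)oxy]nona-3,7-dien-5-ol
Product: 12 (3R,6S)-5-(hydroxymethyl)-6-(3-methylbut-2-en-1-yl)-3-[(triisopropylsilyl)oxy]-3,6-dihydro-2H-pyran-2-ol (both anomers)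
Conditions: CF3CO2H/H2O/THF (1:2:8), 0 °C → rt
Reagents that add atoms: water, O
Why: Acid hydrolysis of the diethyl acetal and of the primary silyl ether; the freed aldehyde is trapped by the hydroxyl held cis across the Z alkene as a six-membered lactol (ring–chain tautomerism), while the hindered secondary triisopropylsilyl ether should survive.

**Step 10**
Reactants: 12 (3R,6S)-5-(hydroxymethyl)-6-(3-methylbut-2-en-1-yl)-3-[(triisopropylsilyl)oxy]-3,6-dihydro-2H-pyran-2-ol
Product: 13 (3R,6S)-5-(bromomethyl)-6-(3-methylbut-2-en-1-yl)-3-[(triisopropylsilyl)oxy]-3,6-dihydro-2H-pyran-2-ol (both anomers)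
Conditions: N-bromosuccinimide, Me2S, CH2Cl2, −30 → 0 °C
Reagents that add atoms: N-bromosuccinimide, O=C1CCC(=O)N1Br
Why: Corey–Kim bromination turns allylic alcohols into bromides by SN2 displacement of an alkoxysulfonium ion and should select the primary allylic hydroxyl over the hemiacetal hydroxyl, whose sulfonium adduct reverts on work-up.

**Step 11**
Reactants: 14 but-2-yn-1-ol
Product: 15 (2Z)-3-iodobut-2-en-1-ol
Conditions: NaAlH2(OCH2CH2OCH3)2, THF, 0 °C → rt; EtOAc; then I2, THF, −78 → 0 °C
Reagents that add atoms: iodine, II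
Why: Hydroxyl-directed trans-hydroalumination followed by iodinolysis with retention gives the Z-iodide with iodine cis to CH2OH (same reaction type as step 3).

**Step 12**
Reactants: 15 (2Z)-3-iodobut-2-en-1-ol
Product: 16 (2Z)-3-iodobut-2-enal
Conditions: MnO2, CH2Cl2, rt, dark
Reagents that add atoms: none
Why: Allylic oxidation with MnO2 is neutral and selective for the allylic alcohol, so the Z-iodoenal should form without alkene isomerisation if kept cold and dark and used promptly.

**Step 13**
Reactants: 13 (3R,6S)-5-(bromomethyl)-6-(3-methylbut-2-en-1-yl)-3-[(triisopropylsilyl)oxy]-3,6-dihydro-2H-pyran-2-ol; 16 (2Z)-3-iodobut-2-enal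
Product: 18 5-O-triisopropylsilyl-bisabola-1,7(14),10-triene-3,5,6,8-tetrol (both C6 epimers), via lactol iodide 17 (not isolated)
Conditions: CrCl2 (8 equiv), NiCl2 (2 mol %), DMF/THF (1:1), 0 °C → rt; 13 added slowly to 16 (1.2 equiv) and the salts
Reagents that add atoms: none
Why: Proposed new method: divalent chromium inserts into the allylic C–Br bond of 13 within minutes without nickel, and the allylchromium adds through its ring carbon (SE2′, closed six-membered chair) to the only free aldehyde present, that of 16, because the aldehyde of 13 is stored as a hemiacetal; this forms C3–C4 and the C7=C14 methylene in 17. Nickel catalysis then turns the slower-reacting alkenyl iodide into an alkenylchromium, which adds to the hydroxy-aldehyde tautomer of the lactol in a 6-exo-trig closure that forms C1–C6 and the cyclohexene while the temporary pyran opens. The closest known reactions are the chromium-mediated allylation of aldehydes by 1-(bromomethyl)cycloalkenes, nickel/chromium-mediated ring closures of iodoalkenyl aldehydes, and additions of organometallics to lactols through their open tautomers; their union in one flask on a lactol is the new element. C4 is set by the dihydropyran, in which the silyloxy group on the neighbouring carbon and the prenyl-bearing carbon both lie on one face so that the aldehyde is delivered to the other, and C3 follows from the chair with the ring CH locked trans to CH2Cr and the iodoalkenyl group equatorial (3,4-trans); C6 forms as a mixture that is erased in step 15 and reset in step 18. The step needs cross-selectivity between two aldehydes (lactol mask, small excess of 16), attack through the substituted allyl terminus (normal for allylchromium) and no 1,4-elimination (the δ-oxygen is a silyl ether, a poor leaving group).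

**Step 14**
Reactants: 18 5-O-triisopropylsilyl-bisabola-1,7(14),10-triene-3,5,6,8-tetrol; 19 angelic acid
Product: 20 3,8-di-O-angeloyl derivative of 18 (C6 hydroxyl free; both C6 epimers)
Conditions: 19 (2.3 equiv), 2,4,6-trichlorobenzoyl chloride, Et3N, toluene, rt; then 18, toluene, 50 °C
Reagents that add atoms: none
Why: Yamaguchi esterification through the preformed mixed anhydride without nucleophilic catalyst should keep the angelate Z; the C3 and C8 hydroxyls should react while the C6 hydroxyl, flanked by the triisopropylsilyloxy carbon and the methyl-bearing alkene carbon, stays free.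

**Step 15**
Reactants: 20 3,8-di-O-angeloyl derivative of 18
Product: 21 3,8-di-O-angeloyl-5-O-triisopropylsilyl-3,5,8-trihydroxybisabola-1,7(14),10-trien-6-one
Conditions: Dess–Martin periodinane, NaHCO3, CH2Cl2, 0 °C → rt
Reagents that add atoms: none
Why: Dess–Martin oxidation of the one remaining (allylic) alcohol converges both C6 epimers to a single enone and marks C6 as the oxygen that is not to be acylated.

**Step 16**
Reactants: 21 3,8-di-O-angeloyl-5-O-triisopropylsilyl-3,5,8-trihydroxybisabola-1,7(14),10-trien-6-one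
Product: 22 3,8-di-O-angeloyl-3,5,8-trihydroxybisabola-1,7(14),10-trien-6-one (free C5 hydroxyl)
Conditions: HF·pyridine, pyridine, THF, 0 °C → rt
Reagents that add atoms: none
Why: Fluoride cleavage of the silyl ether (Si–F bond formation) under buffered conditions that should leave the allylic esters, the enone and the configuration at C5 untouched.

**Step 17**
Reactants: 22 3,8-di-O-angeloyl-3,5,8-trihydroxybisabola-1,7(14),10-trien-6-one; 19 angelic acid
Product: 23 3,5,8-tri-O-angeloyl-3,5,8-trihydroxybisabola-1,7(14),10-trien-6-one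
Conditions: 19 (1.5 equiv), 2,4,6-trichlorobenzoyl chloride, Et3N, toluene, rt; filtered; then 22, toluene, 50 °C
Reagents that add atoms: none
Why: Yamaguchi esterification of the only free hydroxyl; heating the filtered mixed anhydride without added base should limit enolisation at C5 (α to the ketone) and Z→E isomerisation of the angelate.

**Step 18**
Reactants: 23 3,5,8-tri-O-angeloyl-3,5,8-trihydroxybisabola-1,7(14),10-trien-6-one
Product: 24 3,5,8-tri-O-angeloyl-bisabola-1,7(14),10-triene-3,5,6,8-tetrol (C6 hydroxyl cis to the C5 angelate)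
Conditions: NaBH4, CeCl3·7H2O, MeOH/CH2Cl2, −78 °C; AcOH quench at −78 °C
Reagents that add atoms: none
Why: Luche reduction gives chemoselective 1,2-reduction of the enone beside three unsaturated esters; hydride should add anti to the pseudoaxial C5–O bond (axial attack on the half-chair), placing the new C6 hydroxyl cis to the C5 angelate as in the target.

**Step 19**
Reactants: 24 3,5,8-tri-O-angeloyl-bisabola-1,7(14),10-triene-3,5,6,8-tetrol
Product: 25 1,2-epoxide of 24 (oxygen cis to the C6 hydroxyl; C10=C11 alkene intact)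
Conditions: VO(acac)2 (5 mol %), t-BuOOH (in decane), CH2Cl2, 0 °C → rt
Reagents that add atoms: tert-butyl hydroperoxide, CC(C)(C)OO
Why: Vanadium-catalysed hydroxyl-directed epoxidation: the C6 hydroxyl binds the vanadium peroxide and delivers oxygen to C1=C2 on its own face, while the methylene, prenyl and angelate alkenes, which have no allylic hydroxyl, should be left.

**Step 20**
Reactants: 25 1,2-epoxide of 24
Product: 26 target CNP0147918.1
Conditions: D-fructose-derived Shi ketone (1 equiv), KHSO5, NaHCO3, Bu4NHSO4, MeCN/dimethoxymethane/aq. buffer (pH 8), 0 °C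
Reagents that add atoms: potassium peroxymonosulfate, [K+].[O-]S(=O)(=O)OO
Why: Shi asymmetric epoxidation: the electrophilic chiral dioxirane should select the electron-rich trisubstituted C10=C11 alkene over the hindered 1,1-disubstituted methylene and the electron-poor angelates, and the D-fructose-derived ketone should give the 10R epoxide through the spiro transition state; pH 8 limits acyl migration.

**Compound list**
1 | tert-butyldimethyl(prop-2-yn-1-yloxy)silane | C#CCO[Si](C)(C)C(C)(C)C | starting material
2 | ethyl 2,2-diethoxyacetate | CCOC(=O)C(OCC)OCC | starting material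
3 | 5-[(tert-butyldimethylsilyl)oxy]-1,1-diethoxypent-3-yn-2-one | CCOC(OCC)C(=O)C#CCO[Si](C)(C)C(C)(C)C | intermediate
4 | (2R)-5-[(tert-butyldimethylsilyl)oxy]-1,1-diethoxypent-3-yn-2-ol | CCOC(OCC)[C@H](O)C#CCO[Si](C)(C)C(C)(C)C | intermediate
5 | (2R,3Z)-5-[(tert-butyldimethylsilyl)oxy]-1,1-diethoxy-4-iodopent-3-en-2-ol | CCOC(OCC)[C@H](O)/C=C(\I)CO[Si](C)(C)C(C)(C)C | intermediate
6 | (2R,3Z)-5-[(tert-butyldimethylsilyl)oxy]-1,1-diethoxy-4-iodo-2-[(triisopropylsilyl)oxy]pent-3-ene | CCOC(OCC)[C@H](O[Si](C(C)C)(C(C)C)C(C)C)/C=C(\I)CO[Si](C)(C)C(C)(C)C | intermediate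
7 | 4-methylpent-3-en-1-ol | CC(C)=CCCO | starting material
8 | 4-methylpent-3-enal | CC(C)=CCC=O | intermediate
9 | (2R,3Z)-4-{[(tert-butyldimethylsilyl)oxy]methyl}-1,1-diethoxy-8-methyl-2-[(triisopropylsilyl)oxy]nona-3,7-dien-5-ol, both C5 epimers | CCOC(OCC)[C@H](O[Si](C(C)C)(C(C)C)C(C)C)/C=C(\C(O)CC=C(C)C)CO[Si](C)(C)C(C)(C)C | intermediate
10 | (2R,3Z)-4-{[(tert-butyldimethylsilyl)oxy]methyl}-1,1-diethoxy-8-methyl-2-[(triisopropylsilyl)oxy]nona-3,7-dien-5-one | CCOC(OCC)[C@H](O[Si](C(C)C)(C(C)C)C(C)C)/C=C(\C(=O)CC=C(C)C)CO[Si](C)(C)C(C)(C)C | intermediate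
11 | (2R,3Z,5S)-4-{[(tert-butyldimethylsilyl)oxy]methyl}-1,1-diethoxy-8-methyl-2-[(triisopropylsilyl)oxy]nona-3,7-dien-5-ol | CCOC(OCC)[C@H](O[Si](C(C)C)(C(C)C)C(C)C)/C=C(\[C@@H](O)CC=C(C)C)CO[Si](C)(C)C(C)(C)C | intermediate
12 | (3R,6S)-5-(hydroxymethyl)-6-(3-methylbut-2-en-1-yl)-3-[(triisopropylsilyl)oxy]-3,6-dihydro-2H-pyran-2-ol, both anomers | OC1O[C@@H](CC=C(C)C)C(CO)=C[C@H]1O[Si](C(C)C)(C(C)C)C(C)C | intermediate
13 | (3R,6S)-5-(bromomethyl)-6-(3-methylbut-2-en-1-yl)-3-[(triisopropylsilyl)oxy]-3,6-dihydro-2H-pyran-2-ol, both anomers | OC1O[C@@H](CC=C(C)C)C(CBr)=C[C@H]1O[Si](C(C)C)(C(C)C)C(C)C | intermediate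
14 | but-2-yn-1-ol | CC#CCO | starting material
15 | (2Z)-3-iodobut-2-en-1-ol | OC/C=C(/C)I | intermediate
16 | (2Z)-3-iodobut-2-enal | O=C/C=C(/C)I | intermediate
17 | (3R,4R,6S)-4-[(1R,2Z)-1-hydroxy-3-iodobut-2-en-1-yl]-5-methylidene-6-(3-methylbut-2-en-1-yl)-3-[(triisopropylsilyl)oxy]oxan-2-ol, both anomers (not isolated) | OC1O[C@@H](CC=C(C)C)C(=C)[C@H]([C@@H](O)/C=C(/C)I)[C@H]1O[Si](C(C)C)(C(C)C)C(C)C | intermediate
18 | 5-O-triisopropylsilyl-bisabola-1,7(14),10-triene-3,5,6,8-tetrol; C3, C4, C5 and C8 configured as in the target; both C6 epimers | C=C([C@H]1[C@@H](O[Si](C(C)C)(C(C)C)C(C)C)C(O)C(C)=C[C@@H]1O)[C@H](CC=C(C)C)O | intermediate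
19 | angelic acid, (2Z)-2-methylbut-2-enoic acid | C/C=C(/C)C(=O)O | starting material
20 | 3,8-di-O-angeloyl derivative of 18; C6 hydroxyl free; both C6 epimers | C=C([C@H]1[C@@H](O[Si](C(C)C)(C(C)C)C(C)C)C(O)C(C)=C[C@@H]1OC(=O)/C(C)=C\C)[C@H](CC=C(C)C)OC(=O)/C(C)=C\C | intermediate
21 | 3,8-di-O-angeloyl-5-O-triisopropylsilyl-3,5,8-trihydroxybisabola-1,7(14),10-trien-6-one | C=C([C@H]1[C@@H](O[Si](C(C)C)(C(C)C)C(C)C)C(=O)C(C)=C[C@@H]1OC(=O)/C(C)=C\C)[C@H](CC=C(C)C)OC(=O)/C(C)=C\C | intermediate
22 | 3,8-di-O-angeloyl-3,5,8-trihydroxybisabola-1,7(14),10-trien-6-one | C=C([C@H]1[C@@H](O)C(=O)C(C)=C[C@@H]1OC(=O)/C(C)=C\C)[C@H](CC=C(C)C)OC(=O)/C(C)=C\C | intermediate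
23 | 3,5,8-tri-O-angeloyl-3,5,8-trihydroxybisabola-1,7(14),10-trien-6-one | C=C([C@H]1[C@@H](OC(=O)/C(C)=C\C)C(=O)C(C)=C[C@@H]1OC(=O)/C(C)=C\C)[C@H](CC=C(C)C)OC(=O)/C(C)=C\C | intermediate
24 | 3,5,8-tri-O-angeloyl-bisabola-1,7(14),10-triene-3,5,6,8-tetrol; C6 hydroxyl cis to the C5 angelate | C=C([C@H]1[C@@H](OC(=O)/C(C)=C\C)[C@@H](O)C(C)=C[C@@H]1OC(=O)/C(C)=C\C)[C@H](CC=C(C)C)OC(=O)/C(C)=C\C | intermediate
25 | 1,2-epoxide of 24, oxygen cis to the C6 hydroxyl; C10=C11 alkene intact | C=C([C@H]1[C@@H](OC(=O)/C(C)=C\C)[C@@H](O)[C@@]2(C)O[C@H]2[C@@H]1OC(=O)/C(C)=C\C)[C@H](CC=C(C)C)OC(=O)/C(C)=C\C | intermediate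
26 | CNP0147918.1: 10,11-epoxide of 25; 1R,2S,3R,4S,5R,6R,8S,10R in target locants | C=C([C@H]1[C@@H](OC(=O)/C(C)=C\C)[C@@H](O)[C@@]2(C)O[C@H]2[C@@H]1OC(=O)/C(C)=C\C)[C@H](C[C@H]1OC1(C)C)OC(=O)/C(C)=C\C | target

**Totals**
Total steps: 20. Longest linear sequence: 17 (steps 1–4, 6–10, 13–20).

**Steps most likely to fail**

Step 13 (the step carrying the new-method label). The lactol may open too slowly under the chromium conditions, so that protodeiodination of the alkenylchromium or intermolecular coupling overtakes ring closure; self-allylation could also erode cross-selectivity. The fallback sets out from 13 and 16 and uses known chemistry. Only the chromium-mediated allylation is run (CrCl2, THF/DMF, 0 °C, no nickel salt) and lactol iodide 17 is isolated. Then 17 is treated with t-BuLi (4.2 equiv, Et2O/THF, −78 → −20 °C): both hydroxyls are deprotonated, iodine–lithium exchange gives the alkenyllithium, and this adds to the aldehyde tautomer of the lithium lactolate (Parham-type ring closure). The route is rejoined at 18. It makes no new compound (entry F0).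

Step 14. The three hydroxyls may not be told apart well enough, so that acylation reaches C6. The fallback sets out from 18 and removes the need for site selectivity. The silyl ether is cleaved (HF·pyridine, THF) to give bisabola-1,7(14),10-triene-3,5,6,8-tetrol F1. Its only vicinal diol (C5/C6) is oxidised at the allylic C6 carbinol with [(2,9-dimethyl-1,10-phenanthroline)Pd(OAc)]2(OTf)2 (a divalent palladium catalyst) and benzoquinone in MeCN/H2O, giving 3,5,8-trihydroxybisabola-1,7(14),10-trien-6-one F2. All three hydroxyls of F2 are then esterified at once with the mixed anhydride of 19, and the route is rejoined at 23.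

Step 20. Chemoselectivity among four alkene types may be lost, or the C5 acyl group may shift to the free C6 hydroxyl (or the epoxy alcohol may rearrange) in the buffered aqueous medium. The fallback sets out from 23, which has no free hydroxyl and whose ring alkene is deactivated by the ketone. Shi epoxidation there gives the 10,11-epoxide of 23 F3; Luche reduction gives the 10,11-epoxide of 24 F4; the vanadium-directed epoxidation of step 19 then gives 26 directly.

**Further compounds**
F0 | step 13 | none | none
F1 | step 14 | bisabola-1,7(14),10-triene-3,5,6,8-tetrol, both C6 epimers | C=C([C@H]1[C@@H](O)C(O)C(C)=C[C@@H]1O)[C@H](CC=C(C)C)O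
F2 | step 14 | 3,5,8-trihydroxybisabola-1,7(14),10-trien-6-one | C=C([C@H]1[C@@H](O)C(=O)C(C)=C[C@@H]1O)[C@H](CC=C(C)C)O
F3 | step 20 | 10,11-epoxide (10R) of 23 | C=C([C@H]1[C@@H](OC(=O)/C(C)=C\C)C(=O)C(C)=C[C@@H]1OC(=O)/C(C)=C\C)[C@H](C[C@H]1OC1(C)C)OC(=O)/C(C)=C\C
F4 | step 20 | 10,11-epoxide (10R) of 24 | C=C([C@H]1[C@@H](OC(=O)/C(C)=C\C)[C@@H](O)C(C)=C[C@@H]1OC(=O)/C(C)=C\C)[C@H](C[C@H]1OC1(C)C)OC(=O)/C(C)=C\C
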